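The earlier runs and the new flask come from a simulation with constants of no real substance.

Slowness comes first: at 20.0 h the spring run still holds 70.8% of its free monomer, so I reckon in logarithms of the free fraction and ask how many powers of ten each flask gets through.

| setting | winter | spring | gamma | epsilon |
|---|---|---|---|---|
| free monomer | 0.10 M | 0.10 M | 0.10 M | 0.10 M |
| initiator | 1.6 mM | 3.7 mM | 5.0 mM | 3.0 mM |
| remark | run made earlier | run made earlier |  |  |
| time |  |  | 30 h | 60 h |
- winter (time / h: monomer in chains / %, free monomer / %): 1.50: 0.1, 100.4; 3.00: 0.5, 99.0; 6.00: 1.1, 97.5; 12.0: 7.2, 92.6; 20.0: 14.8, 83.9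
- spring (time / h: monomer in chains / %, free monomer / %): 1.50: 1.0, 99.4; 3.00: 1.4, 98.0; 6.00: 4.5, 95.0; 12.0: 14.4, 84.7; 20.0: 28.4, 70.8

(standard deviation of a reading: 0.5 percentage points)
- the earlier runs were read with a standard deviation of 0.5 percentage points
- a reading or a percentage of monomer in chains counts all its forms, free or not
- the flask that ends with the higher amount of monomer in chains, in percent of the free monomer charged, or "neither" when 2 percentage points or less lies between them (gamma / epsilon / neither)
- final monomer in chains, as a percentage of the free monomer charged, in gamma
- final monomer in chains, as a percentage of the free monomer charged, in epsilon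

1. The ruler. Between 12.0 h and 20.0 h, spring gives 103 h for the decade time, the hours in which the free fraction falls by one power of ten at its late pace. I treat that fall as pseudo-first-order.

2. First rung: the lag. Running spring's late line back to a free fraction of one gives 4.59 h, far below the decade time, so I subtract it and otherwise ignore it.

3. Gamma. I scale the decade time inversely with initiator charge, which gives 76.0 h. Its 30 h then covers 0.334 decades, so I reckon 53.7% in chains.

4. Epsilon. Its decade time is longer, 127 h, but 60 h covers 0.437 decades, more than gamma, so I reckon 63.5% in chains. My pick is epsilon, 9.8 percentage points ahead, beyond the margin of 2 points.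

5. Last rung: winter. It reads 187 h, shorter than the 238 h my scaling gives, so I expect epsilon, also charged below spring, to land above my figure.

The forecast says epsilon, with 54% in gamma and 64% in epsilon, and cautions: “Epsilon's long extrapolation is uncertain”.

The flasks give 55.2% in gamma and 74.6% in epsilon, so epsilon ends higher.

    free monomer + initiator → living end + monomer in chains (k = 1.50 × 10⁻⁴ M⁻¹ s⁻¹)
    free monomer + living end → monomer in chains + living end, rate k2*[living end]*[free monomer] (k = 0.00390 M⁻¹ s⁻¹)
    crystals ⇌ monomer in chains, rate k3*(cs3 - [monomer in chains]) while solid is left; crystals form when [monomer in chains] > cs3 (solubility = 47.0 mM, k = 0.00300 s⁻¹)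
    2 initiator → spent initiator (k = 0.00150 M⁻¹ s⁻¹)

Epsilon's free monomer goes from 58.4% at 30.0 h to 25.4% at 60.0 h, a decade time over that span of 83.0 h against my scaled 127 h, while its living end goes from 0.00181 M to 0.00205 M. A further flask, gamma with 0.0085 M of initiator, gets a scaled decade time of 44.7 h, from which I reckon 73.0% in chains; that flask ends with 68.9% in chains.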